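Fraction of the charge converted, multiplied by the charge, is an amount, and across the earlier runs that amount grows at a similar pace. Averaged up to its last reading, grey makes 0.480 mM/h and violet 0.491 mM/h, so the mean of the two is 0.485 mM/h. That is the delivery, the fraction of the charge turned into target each hour times the charge. Ochre, with 0.36 mM of free catalyst against grey's 2.1 mM, delivers 0.401 mM/h on the same average.

| flask | solid substrate | gas | free catalyst | remark | time |
|---|---|---|---|---|---|
| ochre | 15 mM | 7 mM (held) | 0.36 mM | run made earlier |  |
| grey | 15 mM | 7 mM (held) | 2.1 mM | run made earlier |  |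
| violet | 21 mM | 7 mM (held) | 1.5 mM | run made earlier |  |
| maple | 10 mM | 7.0 mM (held) | 2.5 mM |  | 8.0 h |
| larch | 30 mM | 7.0 mM (held) | 0.50 mM |  | 8.0 h |
| elm | 25 mM | 7.0 mM (held) | 2.5 mM |  | 8.0 h |
| alder | 15 mM | 7.0 mM (held) | 1.5 mM |  | 8.0 h |

- ochre (time / h: target / %): 0.417: 0.2; 1.33: 0.3; 2.50: 4.5; 3.00: 6.3; 5.00: 11.5; 6.00: 14.1; 8.00: 21.4
- grey (time / h: target / %): 0.417: 0.2; 1.33: 2.9; 2.50: 8.1; 3.00: 8.7; 5.00: 16.4; 6.00: 21.2; 8.00: 25.6
- violet (time / h: target / %): 1.50: 2.9; 3.00: 7.8; 5.00: 12.0; 6.00: 14.6; 8.00: 18.7

(each reading ± 1 percentage point)

1. the flasks put in order of amount of target, in percent of the solid substrate charged, best first, at 8.0 h (maple / larch / elm / alder)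
2. the amount of target, in percent of the solid substrate charged of the flask you put first, at 8.0 h
3. the amount of target, in percent of the solid substrate charged of the flask you put last, at 8.0 h

- as a solid, counted per litre of solution: solid substrate
- at the start none of the solid substrate is in solution
- at the start none of the gas is in solution
- what has only dissolved of solid substrate counts as not reacted

Two of us read this differently. The first says the fraction converted belongs to the catalyst: grey with 2.1 mM reached 25.6%, ochre with 0.36 mM reached 21.4%, so elm, with 2.5 mM, should stand near grey's fraction.

The second view, which is mine, says the delivery belongs to the solid. Catalyst rose 5.83 times from ochre to grey while delivery rose 1.20 times, and violet, with 21 mM of solid substrate and 1.5 mM of free catalyst, delivers about what grey does with 15 mM and 2.1 mM. So I divide the delivery by each charge: over 8.0 h, my estimate for maple is 38.8%, for alder 25.9% and for elm 15.5%. Larch, with 0.50 mM of free catalyst against ochre's 0.36 mM, I put between 10.7% and 12.9%. Elm separates us: 25.6% against 15.5%.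

The forecast takes the second side, holding that the runs fit “a reaction fed by a saturated solution, or one limited by transfer”, and gives maple > alder > elm > larch, with 35% for maple and 11.5% for larch, so its maple stands below my 38.8%.

The simulation gives maple > alder > elm > larch: maple 40.9%, alder 26.6%, elm 16.4%, larch 11.8%. Elm lies nearer the second view's figure than grey's 25.6%. The first view keeps the lean-catalyst end: from ochre, raising the free catalyst by itself to larch's 0.50 mM moves the target from 22.1% to 23.7%. Larch delivered 0.444 mM/h on average, less than elm's 0.511 mM/h, though these two flasks differ in solid substrate as well.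

    reagent + free catalyst → catalyst intermediate A (k = 33000 /M/h)
    starting material + catalyst intermediate A ⇌ catalyst intermediate B (K = 280 /M, k = 7200 /M/h)
    catalyst intermediate B → free catalyst + target (k = 18.0 /h)
    solid substrate ⇌ starting material, rate k4*(cs4 - [starting material]) while solid is left; crystals form when [starting material] > cs4 (solubility = 5.50 mM, k = 0.0970 /h)
    gas ⇌ reagent, rate k5*(csat - [reagent]) (kL = 0.780 /h)
    starting material + target → side product (k = 9.30 /M/h)

Now read larch at 20 h instead of 8.0 h, all amounts held, and reckon as before. The delivery 0.485 mM/h gives 32.4% of the charge and ochre's 0.401 mM/h gives 26.7%, and this larch stands between them at 30.3%. In larch at that time, 94.3% of the catalyst sits as catalyst intermediate A, the resting state. Of larch's charged solid substrate, 68% is then still there, solid or dissolved.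

The numbers in the tables were generated by integration for substances that don't exist; the scatter is artificial.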